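Carry one number, 0.529, the rung ratio: tris adduct over double product at the last oak reading.

| setting | oak | summer | spring |
|---|---|---|---|
| solid substrate | 0.34 M | 0.50 M | 0.50 M |
| partner | 0.50 M | 0.500 M | 1.50 M |
| remark | run made earlier |  |  |
| time |  | 3.0 h | 3.0 h |

oak run (percent of the solid substrate charged)

| time / min | tris adduct / % | double product / % |
|---|---|---|
| 8.00 | 0.1 | 1.8 |
| 15.0 | 1.1 | 3.5 |
| 20.0 | 0.2 | 5.3 |
| 30.0 | 1.9 | 6.6 |
| 40.0 | 3.6 | 6.8 |

(scatter of a reading: 0.5 percentage points)

- solid, in amounts per volume of the solution: solid substrate
- steps under discussion: partner + first product -> double product; solid substrate <-> starting material; partner + tris adduct -> tetra adduct; 2 partner -> self-condensation product; partner + double product -> tris adduct; starting material + partner -> first product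
- at the start none of the solid substrate is in solution

* which of these holds the largest part of the solid substrate at the end of summer (tris adduct / tetra adduct / solid substrate / first product / double product)
* which of these holds the largest part of the solid substrate at the end of spring (tris adduct / tetra adduct / solid substrate / first product / double product)
* how much tris adduct is there at the end of spring, in percent of the solid substrate charged

Take these two amounts because oak read them, and because the step making each takes one partner. Divide one rate by the other and partner and the clock cancel, leaving how far the chain has gone. Treat the ratio as a reading, since each amount in it scatters by 0.5 percentage points. It stands below one at that oak reading, but higher than the 0.288 read at 30.0 min, so carrying it unchanged into spring is an assumption of mine that oak does not show. Grant double product the partner factor 3.00 over its oak reading, a generous guess of mine, and spring tris adduct comes to 10.8%.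

The forecast differs: first product for summer, tris adduct for spring, 50% of tris adduct, holding that “double converts to tris faster than it forms”.

Summer ends with solid substrate ahead at 40.7%; spring ends with first product ahead at 37.6%, and tris adduct at 3.94%.

    partner + first product → double product (k = 0.102 /M/min)
    solid substrate ⇌ starting material, rate k2*(cs2 - [starting material]) while solid is left; crystals form when [starting material] > cs2 (solubility = 0.110 M, k = 0.497 /min)
    partner + tris adduct → tetra adduct (k = 0.293 /M/min)
    2 partner → self-condensation product (k = 0.107 /M/min)
    partner + double product → tris adduct (k = 0.286 /M/min)
    starting material + partner → first product (k = 0.426 /M/min)

In spring the turnover of self-condensation reaches its midpoint at 1.89 min, earlier than that of dissolving at 0.115 h. Self-condensation takes 74.5% of the partner charge, and partner, the limiting reagent, stands at 0% with solid substrate at 25.8%. Spring double product times the rung ratio gives 4.15% of tris adduct. In the neighbour with 2.5 M of partner, its double product 8.75% gives 4.63%; computed, 4.83%.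

The data are calculated from invented constants, and the scatter is random.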